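Early on the autumn run moves fast and then slows. Its conversion exponent, the logarithm of one over the unconverted part, stands at 0.126 after 0.500 min and 0.265 after 3.00 min, so half of it arrives in that first stretch. I read a clock with a half-life near 0.500 min, and 3.0 min holds 6.00 of them. At 3.00 min the products read in the autumn run account for 31.1% of its coupling partner, so I suspect the partner is lost some other way, and then the final exponent should follow its charge.

| setting | autumn | spring | dusk | flask |
|---|---|---|---|---|
| left-handed substrate | 0.050 M | 0.050 M | 0.025 M | 0.050 M |
| right-handed substrate | 0.050 M | 0.050 M | 0.025 M | 0.050 M |
| coupling partner | 0.075 M | 0.11 M | 0.15 M | 0.150 M |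
| precatalyst | 2.9 mM | 2.9 mM | 2.9 mM | 2.9 mM |
| remark | run made earlier | run made earlier | run made earlier |  |
| time |  |  |  | 3.0 min |

- autumn (time / min: left-handed product / %, right-handed product / %): 0.250: 5.0, 3.8; 0.500: 8.3, 3.5; 1.33: 13.0, 6.5; 3.00: 16.3, 7.0
- spring (time / min: left-handed product / %, right-handed product / %): 0.250: 7.9, 3.8; 0.500: 12.6, 4.0; 1.33: 18.2, 7.3; 3.00: 21.6, 10.4
- dusk (time / min: left-handed product / %, right-handed product / %): 0.250: 10.4, 4.4; 0.500: 17.2, 6.8; 1.33: 24.7, 12.8; 3.00: 29.2, 14.0

(scatter of a reading: 1 percentage point)

- coupling partner is single-handed; left-handed substrate and right-handed substrate are mirror images of each other, charged as a racemate, each of them at the stated concentration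
- the earlier runs were read with a standard deviation of 1 percentage point
- an excess is the difference of the two amounts in percent of their sum
- an excess is below zero if the other one leads
- the handed part of coupling partner does not stay in what it makes, so the products of the two hands are mirror images too

- left-handed product and right-handed product together, in percent of the left-handed substrate and right-handed substrate charged together, at 3.0 min
- excess of left-handed product over right-handed product in the product at 3.0 min
- whether the exchange between left-handed substrate and right-handed substrate keeps pace with the reaction: how far the product's excess at 3.0 min gets from its value without exchange to its value with instant exchange (above 80% keeps pace, below 20% hardly takes part, else lags behind)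

Autumn and spring give a mean of 3.52 M⁻¹. I call this final exponent per molar of partner charged the reach. Dusk, with half the substrate, reads 3.77 M⁻¹. With 0.150 M of partner, my reach gives the flask 41.0%.

The forecast says 41.5%, an excess of 35%, and that the exchange hardly takes part, its ground for the flattening being that “the catalyst dies with time”.

The flask gives 38.1% and an excess of 35.0%, and its exchange lags behind, getting 32% of the way.

    coupling partner + precatalyst → racemization catalyst + spent reagent (k = 0.0660 M⁻¹ s⁻¹)
    coupling partner → decomposed reagent (k = 0.0190 s⁻¹)
    left-handed substrate + racemization catalyst ⇌ right-handed substrate + racemization catalyst, rate k3*[racemization catalyst]*[left-handed substrate] forward; the back reaction follows from the equilibrium constant (k = 12.0 M⁻¹ s⁻¹)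
    coupling partner + left-handed substrate → left-handed product (k = 0.120 M⁻¹ s⁻¹)
    coupling partner + right-handed substrate → right-handed product (k = 0.0510 M⁻¹ s⁻¹)

At 3.00 min the coupling partner, the limiting reagent, is down to 1.1% of its charge, and at the start its decomposition uses it 3.2 times as fast as the coupling to left-handed product does. The flask's own reach is 3.19 M⁻¹, lower than the 3.52 M⁻¹ read from autumn and spring. At 0.26 M of partner that flask's reach gives 56.4%, and the neighbour charged so stands at 57.4%.

The readings are calculated for an exercise.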